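Take time first: 6.0 d lies well past the point where both earlier runs have gone flat, so what you need is the height of that flat at 1 mol% of initiator.

| setting | eta | alpha | flask |
|---|---|---|---|
| starting material | 20 mM | 20 mM | 20 mM |
| partner | 1 equiv | 1 equiv | 1.00 equiv |
| initiator | 0.67 mol% | 1.5 mol% | 1 mol% |
| remark | run made earlier | run made earlier |  |
| time |  |  | 6.0 d |

- eta (time / d: starting material / %, over-reaction product / %, target / %): 0.625: 71.4, 15.3, 15.3; 1.04: 70.2, 21.3, 7.8; 2.08: 70.3, 27.9, 1.0; 4.00: 70.1, 30.0, 0.5; 8.00: 70.0, 29.6, 0
- alpha (time / d: starting material / %, over-reaction product / %, target / %): 0.625: 64.6, 19.0, 17.6; 1.67: 64.3, 32.5, 2.8; 3.00: 64.5, 33.7, 0.5; 5.00: 64.4, 34.3, 0; 8.00: 63.4, 35.3, 0.1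

(readings scatter by 0.5 percentage points)

* the state of affairs at 6.0 d: stopped, and by what, or still going (it is still moving / all of the starting material has reacted / the partner has run out first)
* how much of the starting material has reacted by 6.0 d
* how much over-reaction product there is at 6.0 d, in percent of the starting material charged

- the analysis behind the earlier runs scatters by 0.5 percentage points, standard deviation
- the reaction counts as stopped when no species that holds the starting material changes by six tenths of a point or more over the second half of the time

With the main step alone, starting material and partner passing one to one into target, a charge of 1.00 equiv of partner leaves room for complete conversion, yet the eta run stops with 70.0 % of its starting material standing. Add target passing on to over-reaction product: this takes nothing from the starting material, and in the eta run target falls from 15.3 % to 7.8 % between 0.625 d and 1.04 d, a half-life read there of 0.427 d, so 6.0 d holds 14.1 such half-lives and over-reaction product should end close to the conversion. Then add what you cannot see: [partner] was never read, but starting material remains after the changes die away, so the partner running out first, as limiting reagent, is the outcome that fits, and it must be lost by some other path.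

Now replace each flat by its mean, from the second reading on. You get conversions of 29.8 % for eta and 35.9 % for alpha, each mean scattering by 0.25 percentage points against a gap of 6 points. The loading exponent, the logarithm of the ratio of these conversions over that of the ratio of the initiator loadings, is 0.227. Scaling from eta, I commit to 32.7 % conversion, stopped by the partner, with over-reaction product just under that.

The forecast says the partner has run out first, with conversion 32.5 % (31 % to 34 %) and over-reaction product 32.3 % (30.7 % to 33.9 %). Its power is about 0.2, its conversion lies 0.20 points below mine, and of the stop it says: “partner exhaustion fits best, though this is inferred because partner was not measured”.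

The flask gives the partner has run out first, with 33.1 % conversion and 32.1 % over-reaction product.

    initiator → 2 initiating radical (k = 0.00550 h⁻¹)
    starting material + initiating radical → capped initiator + first chain carrier (k = 5.00 × 10⁵ M⁻¹ s⁻¹)
    partner + first chain carrier → target + second chain carrier (k = 4.40 × 10⁵ M⁻¹ s⁻¹)
    starting material + second chain carrier → by-product + first chain carrier (k = 2.50 × 10⁷ M⁻¹ h⁻¹)
    2 second chain carrier → ended chains A (k = 8.00 × 10⁷ M⁻¹ s⁻¹)
    2 first chain carrier → ended chains B (k = 2.30 × 10⁶ M⁻¹ s⁻¹)
    target → over-reaction product (k = 0.0650 h⁻¹)
    2 partner → homo dimer (k = 19.0 M⁻¹ h⁻¹)

In this flask, the passing of 2 partner into homo dimer has half its turnover behind it by 0.709 h, sooner than the passing of partner and first chain carrier into target and second chain carrier, at 0.150 d. At 6.00 d the flask holds 6.79 mM of homo dimer, which is 13.6 mM of the 20 mM of partner charged, and 0 % of the partner remains. The loading exponent of 0.227 gave 32.7 % here against 33.1 %. In the neighbouring flask with 0.4 mol% of initiator it gives 26.5 %, beside a conversion there of 27.0 %.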